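(The earlier runs and the new flask are simulated on assumed constants; the scatter is artificial.)

**Small charge.** With a small charge I feared that the solid substrate might end inside the 5.0 d allowed, and the feed of intermediate with it. So I set two times against each other: that window, and how long the solid lasts.

| flask | solid substrate | remark | time |
|---|---|---|---|
| green | 0.13 M | run made earlier |  |
| ochre | 0.30 M | run made earlier |  |
| flask | 0.20 M |  | 5.0 d |

- green (time / d: intermediate / %, product / %, solid substrate / %): 1.25: 6.9, 3.4, 42.2; 1.67: 9.7, 5.6, 36.0; 2.00: 11.9, 6.8, 32.3; 2.50: 13.3, 9.7, 25.6; 3.00: 16.4, 12.2, 20.7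
- ochre (time / d: intermediate / %, product / %, solid substrate / %): 1.25: 3.1, 2.2, 74.9; 1.67: 3.5, 2.4, 72.2; 2.00: 4.5, 2.7, 70.8; 2.50: 5.4, 4.3, 67.9; 3.00: 6.9, 5.2, 65.6

(scatter of a reading: 0.3 percentage points)

- solid, in amounts per volume of the solution: solid substrate
- at the start none of the solid substrate is in solution
- a reading or a percentage of product counts all its forms, free or not

1. the moment within 5.0 d at which there is most intermediate
2. the amount of intermediate, in percent of the solid substrate charged, at that time

**Solid life.** By 3.00 d the green and ochre runs had lost 0.103 M and 0.103 M of solid, so I took the same loss for the new flask, leaving it 0.484 of its charge. The ochre readings then fall steadily (zero-order, in the usual term), at 0.0797 d⁻¹ of the flask's charge. The solid life, the time at which that steady pace brings the solid to zero, is 9.07 d, longer than the window by a factor of 1.81. Intermediate was still climbing at the last readings of both runs, so I expected the flask's peak at the window's end, though this gave me no amount.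

**The forecast.** It said 5 d and 14.5%. Its ground: “Solid therefore persists beyond 5 d, and intermediate keeps being fed.”

**The flask.** The flask gave 5.00 d and 15.7%, with 35.9% of its solid standing at 5.00 d. My reckoning by the solid life had given 32.4% there.

    starting material + product ⇌ idle adduct, settled at all times (K = 1.69 M⁻¹)
    intermediate ⇌ product (K = 0.930, k = 8.59 × 10⁻⁴ min⁻¹)
    solid substrate ⇌ starting material, rate k3*(cs3 - [starting material]) while solid is left; crystals form when [starting material] > cs3 (solubility = 0.0710 M, k = 0.00157 min⁻¹)
    starting material ⇌ intermediate (K = 1.20, k = 1.81 × 10⁻⁴ min⁻¹)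

**Earlier reading.** Read at 3.0 d, the same flask lies 3.02 times inside its solid life, so I expect its highest intermediate at the reading, with 48.4% solid. It gives 10.4% as highest, 10.4% at the reading, and 48.4% solid.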